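The late readings are where the two earlier runs part. By 10.0 min, Saturday's run has lost 7.5 percentage points of the charge as left-handed substrate and Sunday's 12 points, while the right-handed substrate stays within scatter of where it began. So we count the left-handed loss as the reacted part.

| setting | Saturday's | Sunday's | flask |
|---|---|---|---|
| left-handed substrate | 0.47 M | 0.47 M | 0.47 M |
| right-handed substrate | 0.47 M | 0.47 M | 0.47 M |
| partner | 0.99 M | 1.6 M | 0.705 M |
| precatalyst | 0.94 mM | 0.94 mM | 0.94 mM |
| remark | run made earlier | run made earlier |  |
| time |  |  | 12 min |

| run | time / min | left-handed substrate / % | right-handed substrate / % |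
|---|---|---|---|
| Saturday's | 1.50 | 51.7 | 51.6 |
| Saturday's | 3.00 | 50.2 | 50.7 |
| Saturday's | 5.00 | 48.7 | 49.7 |
| Saturday's | 6.00 | 48.5 | 50.3 |
| Saturday's | 8.00 | 45.6 | 49.5 |
| Saturday's | 10.0 | 42.5 | 50.2 |
| Sunday's | 1.50 | 48.2 | 49.7 |
| Sunday's | 3.00 | 47.9 | 50.9 |
| Sunday's | 5.00 | 45.6 | 49.1 |
| Sunday's | 6.00 | 46.1 | 50.7 |
| Sunday's | 8.00 | 43.4 | 50.2 |
| Sunday's | 10.0 | 38.4 | 49.8 |

(standard deviation of a reading: 1 percentage point)

1. part of the left-handed substrate and right-handed substrate charged together that has reacted at 12 min
2. excess of left-handed product over right-handed product in the product at 12 min
3. excess of right-handed substrate over left-handed substrate among what is left of the two at 12 min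

- free catalyst is single-handed; left-handed substrate and right-handed substrate are mirror images of each other, charged as a racemate, each of them at the stated concentration
- an excess is the difference of the two amounts in percent of their sum
- an excess is below zero if the other one leads

Two chemists stand at the board and read the same curve. Saturday's run loses more after 5.00 min than before it, so both take the loss as growing with time squared, as under slow initiation, where the precatalyst releases working catalyst steadily. They part over the partner.

The second chemist points out that the new flask holds more partner than left-handed substrate and says the partner stays out of the rate, so the two runs differ by scatter. Their mean, carried forward by time squared, gives 13.8% reacted at 12 min.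

The first chemist answers that the runs differ by 4.1 points, against a scatter of 1 point per reading, and so divides the partner out. At the last reading that chemist writes the partner and precatalyst charges as fractions of the left-handed substrate charge, divides the fraction lost by both, takes the square root and divides by the time. Saturday's run reads 0.422 min⁻¹ and Sunday's 0.413 min⁻¹, with a mean of 0.417 min⁻¹. This mean is the induction rate, defined so that the fraction lost equals the two charge fractions times the square of induction rate and time. The precatalyst factor is assumed, since both runs charged the same amount. My reckoning for the flask then gives 7.52%.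

The forecast stands on the first side: “so the order in partner is about 1”. It says 8% reacted, above my figure, as it allows for a steeper curve, with 95% for eP and 8.3% for eS.

The simulation gives 7.19% reacted, eP 90.2% and eS 6.98%.

    partner + catalyst intermediate B → free catalyst + right-handed product (k = 14.0 M⁻¹ min⁻¹)
    partner → decomposed reagent (k = 0.0120 min⁻¹)
    free catalyst + left-handed substrate ⇌ catalyst intermediate A (K = 6.40 M⁻¹, k = 520 M⁻¹ min⁻¹)
    free catalyst + right-handed substrate ⇌ catalyst intermediate B (K = 0.690 M⁻¹, k = 3800 M⁻¹ min⁻¹)
    partner ⇌ dormant form (K = 0.410, k = 0.0130 min⁻¹)
    precatalyst → free catalyst (k = 0.0960 min⁻¹)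
    partner + catalyst intermediate A → free catalyst + left-handed product (k = 40.0 M⁻¹ min⁻¹)

The flask goes to the first chemist: 7.19% lies nearer 7.52% than 13.8%. The induction rate 0.417 min⁻¹ also gives 3.04% for the neighbour with 3.8 × 10⁻⁴ M of precatalyst, which reaches 3.04%. The second view has its region at high partner: the neighbour with 1.8 M of partner reaches 16.0%, nearer 13.8% than the 19.2% reckoned from the induction rate. In the flask, the precatalyst's half-life of 7.22 min is far longer than the 1.7 s of catalyst intermediate A by its step with partner at 5.42 min. At 12.0 min the precatalyst still holds 31.6% of the catalyst charged.

The earlier runs and the new flask were computed for an exercise, and the scatter is random.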